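The cyclobutane is numbered so that C1 and C3 carry the aryl groups and C2 and C4 the acyl groups. The route rests on cutting ring bond C1–C2. The order aryl, acyl, aryl, acyl around this ring is the one found along C6, C3, C4 and C5 of a 4,6-diaryl-2-pyranone-5-carboxylate, whose C2 carbonyl already sits on C3. Photochemical 4π closure joins pyranone C3 and C6. In one operation this gives the four-membered carbocycle with all four substituents in place, plus a strained β-lactone whose benzylic C–O bond invites reductive opening. The precursor is a flat, achiral pyranone tert-butyl ester made from a β-keto ester and an arylpropiolate.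

Key step: step 4

Remark on stereochemistry: the target SMILES decodes to the centrosymmetric isomer (aryl trans to aryl, acyl trans to acyl, each acyl cis to one neighbouring aryl). It is achiral, so every chiral intermediate is made as a racemate and its SMILES shows one enantiomer.

Remark on design:
- The pyranone ester is tert-butyl. It is inert in the photochemical and reductive steps and is later converted directly into the acid chloride, so hydroxide never meets the two enolisable ring carbons. Its preparation lies off the longest linear sequence.
- The photoproduct holds a tertiary, benzylic, allylic and strained C–O bond. It is therefore neither warmed nor concentrated, and the next step uses exactly this lability.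
- Undirected hydrogenation of the later cyclobutene would give the all-cis isomer, so that reduction is run under carboxyl direction.

Step 1
Reactants: 1 4-iodo-1,2-dimethoxybenzene (4-iodoveratrole); 2 ethyl propiolate
Product: 3 ethyl 3-(3,4-dimethoxyphenyl)prop-2-ynoate
Conditions: PdCl2(PPh3)2 (2 mol %), CuI (4 mol %), K2CO3 (2 equiv), 2 (3 equiv, in portions), THF, 65 °C
Reagents that add atoms: none
Why: Sonogashira coupling, in which the carbonate base replaces the usual amine so that the electrophilic propiolate is not consumed by aza-Michael addition, and in which no stereocenter is formed.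

Step 2
Reactants: 4 tert-butyl acetate; 5 3,4-dimethoxybenzoyl chloride
Product: 7 tert-butyl 3-(3,4-dimethoxyphenyl)-3-oxopropanoate, via lithium enolate of tert-butyl acetate 6 (not isolated)
Conditions: 4 (2.2 equiv), LiN(iPr)2 (2.2 equiv), THF, −78 °C; then 5, −78 → 0 °C; aq NH4Cl
Reagents that add atoms: none
Why: Crossed Claisen condensation of a preformed ester enolate with a non-enolisable acid chloride, where the second equivalent of enolate deprotonates the β-keto ester as it forms and thus prevents double acylation.

Step 3
Reactants: 3 ethyl 3-(3,4-dimethoxyphenyl)prop-2-ynoate; 7 tert-butyl 3-(3,4-dimethoxyphenyl)-3-oxopropanoate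
Product: 9 tert-butyl 4,6-bis(3,4-dimethoxyphenyl)-2-oxo-2H-pyran-5-carboxylate, via Michael adduct 8 (not isolated)
Conditions: Cs2CO3 (50 mol %), DMF, 80 °C
Reagents that add atoms: none
Why: Michael addition of the β-keto ester carbon to the aryl-bearing alkyne carbon followed by lactonisation of the enol oxygen onto the ethyl ester (the classical β-keto ester/arylpropiolate route to 2-pyranones), with the delocalised anion of 8 allowing the alkene geometry to adjust so that all material can close.

Step 4
Reactants: 9 tert-butyl 4,6-bis(3,4-dimethoxyphenyl)-2-oxo-2H-pyran-5-carboxylate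
Product: 10 rac-tert-butyl 1,5-bis(3,4-dimethoxyphenyl)-3-oxo-2-oxabicyclo[2.2.0]hex-5-ene-6-carboxylate (cis-fused)
Conditions: hν (365 nm LED), degassed CH2Cl2 (5 mM), −40 °C, flow coil; cold solution used directly
Reagents that add atoms: none
Why: Proposed new method: excitation of the pyranone to its singlet state is expected to trigger a disrotatory 4π electrocyclisation of the C3=C4–C5=C6 diene that bonds C3 to C6 (ring bond C1–C2 of the target). The closest known reaction type is the photochemical valence isomerisation of 2-pyranone and of alkyl 2-pyranone-5-carboxylates to 2-oxabicyclo[2.2.0]hex-5-en-3-ones, which has not been shown for 4,6-diaryl members. The one new bond closes the cyclobutene in the 4π electrocyclic mode and leaves O1 and C2 as a two-atom bridge across it, so the β-lactone ring is what remains of the six-membered ring and needs no closure of its own. The two new stereocenters, C1 and C4 of the bicycle, are tied together by geometry because a two-atom bridge can span a cyclobutene only in cis fashion, and the racemate suffices since the target is achiral. The closure must beat triplet [2+2] dimerisation, electrocyclic opening to the acyl ketene and secondary loss of CO2, which is addressed by high dilution and low temperature, by an aprotic solvent in which the ketene can only reclose to 9, and by 365 nm light that the extended 6-arylpyranone chromophore of 9 should absorb much better than the cinnamate-like chromophore of 10. The most likely thermal leak, heterolysis of the benzylic C1–O bond of 10, is harmless, since the 1,3-diarylcyclobutenyl cation so formed is mirror-symmetric and collapse at either end returns 10 or its enantiomer.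

Step 5
Reactants: 10 rac-tert-butyl 1,5-bis(3,4-dimethoxyphenyl)-3-oxo-2-oxabicyclo[2.2.0]hex-5-ene-6-carboxylate
Product: 12 rac-cis-3-(tert-butoxycarbonyl)-2,4-bis(3,4-dimethoxyphenyl)cyclobut-2-ene-1-carboxylic acid (C1 carboxyl cis to C4 aryl), via cyclobutenyl cation 11 (not isolated)
Conditions: Et3SiH (5 equiv), CF3CO2H (3 equiv), CH2Cl2, −40 → 0 °C; aq NaHCO3 extraction, then acidification (neutral 9 recovered)
Reagents that add atoms: none
Why: Ionic hydrogenation (silane plus acid), a reduction known for benzylic and tertiary C–O bonds including those of aryl-substituted lactones: acid-assisted heterolysis of the strained C1–O bond gives the mirror-symmetric cation 11, the silane delivers hydride to either aryl-bearing terminus from the face opposite to the carboxyl group on the adjacent carbon, which places that aryl cis to CO2H, and both termini lead to the same racemate so that regiochemistry is of no consequence.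

Step 6
Reactants: 12 rac-cis-3-(tert-butoxycarbonyl)-2,4-bis(3,4-dimethoxyphenyl)cyclobut-2-ene-1-carboxylic acid
Product: 13 rac-(r-1,t-2,t-3,c-4)-3-(tert-butoxycarbonyl)-2,4-bis(3,4-dimethoxyphenyl)cyclobutane-1-carboxylic acid
Conditions: [Ir(cod)(PCy3)(py)]PF6 (10 mol %), H2 (20 bar), CH2Cl2, 25 °C
Reagents that add atoms: none
Why: Substrate-directed homogeneous hydrogenation, known for β,γ-unsaturated cyclic carboxyl derivatives with this cationic iridium complex: binding of the C1 carboxyl oxygen holds the metal dihydride on the carboxyl face, so both hydrogens are added syn from that face and the C2 aryl and C3 ester are pushed to the other face, which sets the last two stereocenters (aryl trans to aryl, carbonyl trans to carbonyl).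

Step 7
Reactants: 13 rac-(r-1,t-2,t-3,c-4)-3-(tert-butoxycarbonyl)-2,4-bis(3,4-dimethoxyphenyl)cyclobutane-1-carboxylic acid
Product: 14 (r-1,c-2,t-3,t-4)-2,4-bis(3,4-dimethoxyphenyl)cyclobutane-1,3-dicarbonyl dichloride (centrosymmetric)
Conditions: SOCl2 (neat, excess), closed flask, 25 °C; evaporation with toluene
Reagents that add atoms: thionyl chloride, O=S(Cl)Cl
Why: Acid chloride formation with SOCl2, which also converts tert-butyl esters directly into acid chlorides under catalysis by HCl (here released as the free acid reacts first), so that both carboxyl groups are activated without any base and the two enolisable ring carbons keep their configuration.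

Step 8
Reactants: 14 (r-1,c-2,t-3,t-4)-2,4-bis(3,4-dimethoxyphenyl)cyclobutane-1,3-dicarbonyl dichloride; 15 5,6-dihydropyridin-2(1H)-one
Product: 17 target 1,1'-[(r-1,c-2,t-3,t-4)-2,4-bis(3,4-dimethoxyphenyl)cyclobutane-1,3-dicarbonyl]bis(5,6-dihydropyridin-2(1H)-one), via lithium lactamate 16 (not isolated)
Conditions: 15 (2.2 equiv), n-BuLi (2.1 equiv), THF, −78 °C; then 14, THF, −78 → −20 °C
Reagents that add atoms: none
Why: N-acylation of a lithium lactamate by an acid chloride, the usual entry to N-acyl-5,6-dihydropyridin-2-ones, which at −78 °C is much faster than ketene formation or enolisation so that all four ring stereocenters are carried over unchanged.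

Compound list
1 | 4-iodo-1,2-dimethoxybenzene | COc1ccc(I)cc1OC | starting material
2 | ethyl propiolate | C#CC(=O)OCC | starting material
3 | ethyl 3-(3,4-dimethoxyphenyl)prop-2-ynoate | CCOC(=O)C#Cc1ccc(OC)c(OC)c1 | intermediate
4 | tert-butyl acetate | CC(=O)OC(C)(C)C | starting material
5 | 3,4-dimethoxybenzoyl chloride | COc1ccc(C(=O)Cl)cc1OC | starting material
6 | lithium enolate of tert-butyl acetate | C=C([O-])OC(C)(C)C.[Li+] | intermediate
7 | tert-butyl 3-(3,4-dimethoxyphenyl)-3-oxopropanoate | COc1ccc(C(=O)CC(=O)OC(C)(C)C)cc1OC | intermediate
8 | 1-tert-butyl 5-ethyl (3E)-2-(3,4-dimethoxybenzoyl)-3-(3,4-dimethoxyphenyl)pent-3-enedioate (C2 enolisable, not defined) | CCOC(=O)/C=C(c1ccc(OC)c(OC)c1)\C(C(=O)OC(C)(C)C)C(=O)c1ccc(OC)c(OC)c1 | intermediate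
9 | tert-butyl 4,6-bis(3,4-dimethoxyphenyl)-2-oxo-2H-pyran-5-carboxylate | CC(C)(C)OC(=O)c1c(-c2ccc(OC)c(OC)c2)cc(=O)oc1-c1ccc(OC)c(OC)c1 | intermediate
10 | rac-tert-butyl 1,5-bis(3,4-dimethoxyphenyl)-3-oxo-2-oxabicyclo[2.2.0]hex-5-ene-6-carboxylate, cis-fused | O=C3O[C@]1(c2ccc(OC)c(OC)c2)C(C(=O)OC(C)(C)C)=C(c2ccc(OC)c(OC)c2)[C@@H]13 | intermediate
11 | 2-(tert-butoxycarbonyl)-4-carboxy-1,3-bis(3,4-dimethoxyphenyl)cyclobutenyl cation trifluoroacetate (mirror-symmetric, one resonance form drawn) | OC(=O)C1C(c2ccc(OC)c(OC)c2)=C(C(=O)OC(C)(C)C)[C+]1c1ccc(OC)c(OC)c1.[O-]C(=O)C(F)(F)F | intermediate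
12 | rac-cis-3-(tert-butoxycarbonyl)-2,4-bis(3,4-dimethoxyphenyl)cyclobut-2-ene-1-carboxylic acid | O=C(O)[C@@H]1C(c2ccc(OC)c(OC)c2)=C(C(=O)OC(C)(C)C)[C@@H]1c1ccc(OC)c(OC)c1 | intermediate
13 | rac-(r-1,t-2,t-3,c-4)-3-(tert-butoxycarbonyl)-2,4-bis(3,4-dimethoxyphenyl)cyclobutane-1-carboxylic acid | COc1ccc([C@H]2[C@@H](C(=O)OC(C)(C)C)[C@H](c3ccc(OC)c(OC)c3)[C@@H]2C(=O)O)cc1OC | intermediate
14 | (r-1,c-2,t-3,t-4)-2,4-bis(3,4-dimethoxyphenyl)cyclobutane-1,3-dicarbonyl dichloride | COc1ccc([C@H]2[C@H](C(=O)Cl)[C@H](c3ccc(OC)c(OC)c3)[C@H]2C(=O)Cl)cc1OC | intermediate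
15 | 5,6-dihydropyridin-2(1H)-one | O=C1C=CCCN1 | starting material
16 | lithium salt of 5,6-dihydropyridin-2(1H)-one | O=C1C=CCC[N-]1.[Li+] | intermediate
17 | 1,1'-[(r-1,c-2,t-3,t-4)-2,4-bis(3,4-dimethoxyphenyl)cyclobutane-1,3-dicarbonyl]bis(5,6-dihydropyridin-2(1H)-one) | COc1ccc([C@H]2[C@H](C(=O)N3CCC=CC3=O)[C@H](c3ccc(OC)c(OC)c3)[C@H]2C(=O)N2CCC=CC2=O)cc1OC | target

Total step count: 8. Longest linear sequence: 7 (steps 1, 3, 4, 5, 6, 7, 8; step 2 runs in parallel).

Steps most likely to fail

1. Step 4 (labelled).
- The excited state may decay without closing: by charge transfer between the electron-rich aryl groups and the pyranone, by fluorescence, or by intersystem crossing followed by dimerisation. The bicycle may also revert thermally before it is trapped.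
- The fallback uses known chemistry and a different ring construction. It sets out from 1 and comes back at 14.
- Heck reaction of 1 with acrylic acid (Pd(OAc)2, P(o-tol)3, Et3N, MeCN, 80 °C) should give (E)-3,4-dimethoxycinnamic acid F1, whose crystals pack head-to-tail in centrosymmetric pairs.
- Irradiation of the ground solid should then effect the topochemical [2+2] photodimerisation to (r-1,c-2,t-3,t-4)-2,4-bis(3,4-dimethoxyphenyl)cyclobutane-1,3-dicarboxylic acid F2. SOCl2 converts this diacid into 14.

2. Step 6.
- Hydrogen may be taken up from the open face, away from the carboxyl and C4 aryl groups (loss of direction). The catalyst may also fail to turn over at the crowded tetrasubstituted alkene.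
- The fallback exchanges the directing group through a redox detour. It sets out from 12 and comes back at 13.
- BH3·THF (0 °C) should reduce the acid chemoselectively to tert-butyl rac-cis-2,4-bis(3,4-dimethoxyphenyl)-3-(hydroxymethyl)cyclobut-1-ene-1-carboxylate F3.
- Hydroxyl-directed hydrogenation of this homoallylic alcohol with [Ir(cod)(PCy3)(py)]PF6 uses the most reliable directing group for this complex. It should give tert-butyl rac-2,4-bis(3,4-dimethoxyphenyl)-3-(hydroxymethyl)cyclobutane-1-carboxylate F4, with the relative configuration of 13.
- TEMPO (cat.)/PhI(OAc)2 in aqueous MeCN then oxidises the primary alcohol to the acid 13.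

3. Step 5.
- Hydride may be captured on the carboxyl face if product stability overrides approach control. The tert-butyl group may be lost prematurely under acid, or the bicycle may revert before it ionises.
- The fallback replaces cation capture by a nucleophilic hydride acting on the intact bicycle. It sets out from 10 and comes back at 12 without any new compound.
- The monovalent copper hydride [(Ph3P)CuH]6 in toluene is added to the cold photolysate. It should add hydride to the aryl-bearing enoate carbon C5 from the convex face, while the covalent lactone still blocks the concave face.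
- The enolate then expels the carboxylate from C1. This anti SN2′ addition–elimination is a reaction type known for 2-(1-acyloxyalkyl)acrylates.

Further compounds
F1 | step 4 | (E)-3,4-dimethoxycinnamic acid | COc1ccc(/C=C/C(=O)O)cc1OC
F2 | step 4 | (r-1,c-2,t-3,t-4)-2,4-bis(3,4-dimethoxyphenyl)cyclobutane-1,3-dicarboxylic acid | COc1ccc([C@H]2[C@H](C(=O)O)[C@H](c3ccc(OC)c(OC)c3)[C@H]2C(=O)O)cc1OC
F3 | step 6 | tert-butyl rac-cis-2,4-bis(3,4-dimethoxyphenyl)-3-(hydroxymethyl)cyclobut-1-ene-1-carboxylate | OC[C@@H]1C(c2ccc(OC)c(OC)c2)=C(C(=O)OC(C)(C)C)[C@@H]1c1ccc(OC)c(OC)c1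
F4 | step 6 | tert-butyl rac-2,4-bis(3,4-dimethoxyphenyl)-3-(hydroxymethyl)cyclobutane-1-carboxylate (relative configuration as in 13) | COc1ccc([C@H]2[C@@H](C(=O)OC(C)(C)C)[C@H](c3ccc(OC)c(OC)c3)[C@@H]2CO)cc1OC
F0 | step 5 | none | none
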